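**Retrosynthetic overview**

- Ring A is disconnected last. The flavone C5–C4a bond comes from thermal ring expansion of a 4-methoxy-4-(4-pyranon-6-yl)-3-prenyloxycyclobut-2-enone (cyclobutenone to dienylketene to phenol).
- The strategy rests on ring A: C5(OH) and C8(OMe) are para, with C6(H) and C7(O-prenyl) between them. This C5–C6–C7–C8 unit is C1–C2–C3–C4 of the cyclobutenone, and the fusion bond C4a–C8a is the C5=C6 enol-ether double bond of a 2-aryl-3-methoxy-4H-pyran-4-one.
- The cyclobutenone is assembled by C6-lithiation of that pyranone, 1,2-addition to prenyl semisquarate (from diisopropyl squarate by mono-reduction, acid-induced loss of isopropanol and alkoxy exchange with prenol) and O-methylation.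
- Ring C comes from furan and O-TIPS-vanillin: furyl carbinol, Achmatowicz pyranone, methyl acetal, epoxide, acid rearrangement to the 3-hydroxy-4-pyranone, O-methylation.
- Order of rings: ring B is bought (vanillin), ring C is made second, ring A is closed last; fluoride desilylation ends the route.

Key step: step 13

Remark: the target is achiral. The stereocentres of 5–8, 12, 17, 18 and 20 are carried as racemates or diastereomer mixtures because each is erased when rings C and A become aromatic.

Step 1
Reactants: 1 vanillin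
Product: 2 3-methoxy-4-(triisopropylsilyloxy)benzaldehyde
Conditions: TIPSCl, imidazole, DMF, rt
Reagents that add atoms: triisopropylsilyl chloride, CC(C)[Si](Cl)(C(C)C)C(C)C
Why: Standard phenol silylation; the hindered aryl TIPS ether should tolerate organolithiums, peroxides, mild acid and MeI/Ag2O and is cleaved at the end by fluoride without touching the prenyl ether.

Step 2
Reactants: 2 3-methoxy-4-(triisopropylsilyloxy)benzaldehyde; 3 furan
Product: 5 furan-2-yl[3-methoxy-4-(triisopropylsilyloxy)phenyl]methanol (racemic), via 2-lithiofuran 4 (not isolated)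
Conditions: furan, n-BuLi, THF, 0 °C; then 2, −78 °C; H2O quench
Reagents that add atoms: none
Why: Alpha-lithiation of furan followed by 1,2-addition of the furyllithium to the non-enolisable aldehyde; the carbinol centre forms racemic and is erased later.

Step 3
Reactants: 5 furan-2-yl[3-methoxy-4-(triisopropylsilyloxy)phenyl]methanol
Product: 6 6-hydroxy-2-[3-methoxy-4-(triisopropylsilyloxy)phenyl]-2H-pyran-3(6H)-one (mixture of diastereomers)
Conditions: VO(acac)2 (cat.), t-BuOOH (decane), CH2Cl2, 0 °C to rt
Reagents that add atoms: tert-butyl hydroperoxide, CC(C)(C)OO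
Why: Achmatowicz rearrangement, in which hydroxyl-directed, halogen-free oxidation of the furan gives the cis-enedione that closes to the pyranone hemiacetal while the electron-rich arene is spared; the anomeric centre forms as a mixture and does not matter.

Step 4
Reactants: 6 6-hydroxy-2-[3-methoxy-4-(triisopropylsilyloxy)phenyl]-2H-pyran-3(6H)-one
Product: 7 6-methoxy-2-[3-methoxy-4-(triisopropylsilyloxy)phenyl]-2H-pyran-3(6H)-one (mixture of diastereomers)
Conditions: HC(OMe)3, BF3·OEt2 (cat.), CH2Cl2, 0 °C
Reagents that add atoms: trimethyl orthoformate, COC(OC)OC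
Why: Acid-catalysed acetal exchange through the ring oxocarbenium ion, the usual capping of Achmatowicz hemiacetals, which blocks base-induced ring opening in the next step; the anomeric configuration is irrelevant.

Step 5
Reactants: 7 6-methoxy-2-[3-methoxy-4-(triisopropylsilyloxy)phenyl]-2H-pyran-3(6H)-one
Product: 8 4,5-epoxy-6-methoxy-2-[3-methoxy-4-(triisopropylsilyloxy)phenyl]tetrahydro-2H-pyran-3-one (mixture of diastereomers)
Conditions: t-BuOOH, DBU (cat.), CH2Cl2, 0 °C
Reagents that add atoms: tert-butyl hydroperoxide, CC(C)(C)OO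
Why: Weitz–Scheffer nucleophilic epoxidation of the enone (conjugate addition of the peroxide anion, then ring closure), expected anti to the acetal methoxy group; all stereocentres are erased in step 6.

Step 6
Reactants: 8 4,5-epoxy-6-methoxy-2-[3-methoxy-4-(triisopropylsilyloxy)phenyl]tetrahydro-2H-pyran-3-one
Product: 9 3-hydroxy-2-[3-methoxy-4-(triisopropylsilyloxy)phenyl]-4H-pyran-4-one
Conditions: TsOH·H2O (cat.), toluene, 80 °C
Reagents that add atoms: none
Why: Acid-catalysed Meinwald-type isomerisation of the alpha,beta-epoxy ketone to the 3,4-dione, beta-elimination of methanol from C6 and enolisation to the 3-hydroxy-4-pyranone, the same epoxy-ketone rearrangement that converts the 2-methyl analogue into maltol.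

Step 7
Reactants: 9 3-hydroxy-2-[3-methoxy-4-(triisopropylsilyloxy)phenyl]-4H-pyran-4-one
Product: 10 3-methoxy-2-[3-methoxy-4-(triisopropylsilyloxy)phenyl]-4H-pyran-4-one
Conditions: MeI, K2CO3, acetone, 40 °C
Reagents that add atoms: iodomethane, CI
Why: Williamson O-methylation of the acidic enolic 3-OH (acidity comparable to maltol) under conditions mild enough to leave the aryl silyl ether in place.

Step 8
Reactants: 11 diisopropyl squarate
Product: 12 4-hydroxy-2,3-diisopropoxycyclobut-2-en-1-one (racemic)
Conditions: LiAlH(OtBu)3, THF, −78 to 0 °C; aqueous work-up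
Reagents that add atoms: none
Why: Selective 1,2-mono-reduction of one squarate carbonyl by a hindered, mild hydride, the resulting alkoxide deactivating the ring against a second reduction; the new centre is racemic and lost in step 9.

Step 9
Reactants: 12 4-hydroxy-2,3-diisopropoxycyclobut-2-en-1-one
Product: 13 3-isopropoxycyclobut-3-ene-1,2-dione
Conditions: conc. HCl (cat.), CH2Cl2, rt
Reagents that add atoms: none
Why: Acid-catalysed allylic transposition, in which ionisation of the hydroxyl gives an alkoxy-stabilised cyclobutenyl cation that is captured by water at the distal alkoxy carbon with loss of isopropanol, the established conversion of reduced squarates into semisquarates.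

Step 10
Reactants: 13 3-isopropoxycyclobut-3-ene-1,2-dione; 14 prenol (3-methylbut-2-en-1-ol)
Product: 15 3-(3-methylbut-2-enyloxy)cyclobut-3-ene-1,2-dione
Conditions: prenol (excess), i-Pr2NEt (cat.), CH2Cl2, 0 °C to rt, i-PrOH stripped under reduced pressure; kept neutral and cold, used at once
Reagents that add atoms: none
Why: Base-catalysed transesterification of the vinylogous ester by addition–elimination at C3, the exchange known for squarate esters in alcohols with tertiary amines, driven here by excess prenol and removal of the more volatile isopropanol.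

Step 11
Reactants: 10 3-methoxy-2-[3-methoxy-4-(triisopropylsilyloxy)phenyl]-4H-pyran-4-one; 15 3-(3-methylbut-2-enyloxy)cyclobut-3-ene-1,2-dione
Product: 17 4-hydroxy-4-{5-methoxy-6-[3-methoxy-4-(triisopropylsilyloxy)phenyl]-4-oxo-4H-pyran-2-yl}-3-(3-methylbut-2-enyloxy)cyclobut-2-en-1-one (racemic), via 6-lithiopyranone 16 (not isolated)
Conditions: LiTMP (from TMPH, n-BuLi), THF, −78 °C, short metalation; then 15, −78 °C; AcOH quench at −78 °C
Reagents that add atoms: none
Why: Kinetic deprotonation of the vinylic C6–H beside the ring oxygen by a hindered lithium amide (as in C2-lithiation of chromones), then 1,2-addition of the vinyllithium to the ketone-like carbonyl flanking C–O-prenyl, the usual regiochemistry for organolithium additions to 3-alkoxycyclobutenediones; the new quaternary carbinol centre is racemic and later becomes aromatic C8.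

Step 12
Reactants: 17 4-hydroxy-4-{5-methoxy-6-[3-methoxy-4-(triisopropylsilyloxy)phenyl]-4-oxo-4H-pyran-2-yl}-3-(3-methylbut-2-enyloxy)cyclobut-2-en-1-one
Product: 18 4-methoxy-4-{5-methoxy-6-[3-methoxy-4-(triisopropylsilyloxy)phenyl]-4-oxo-4H-pyran-2-yl}-3-(3-methylbut-2-enyloxy)cyclobut-2-en-1-one (racemic)
Conditions: MeI (excess), Ag2O, 4 Å MS, MeCN, rt, dark
Reagents that add atoms: iodomethane, CI
Why: Purdie (silver oxide) methylation of the tertiary alcohol under near-neutral conditions, as used for 4-hydroxycyclobutenones; soft MeI should not O-alkylate the pyranone carbonyl as a hard methylating agent would.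

Step 13
Reactants: 18 4-methoxy-4-{5-methoxy-6-[3-methoxy-4-(triisopropylsilyloxy)phenyl]-4-oxo-4H-pyran-2-yl}-3-(3-methylbut-2-enyloxy)cyclobut-2-en-1-one
Product: 21 5-hydroxy-3,8-dimethoxy-2-[3-methoxy-4-(triisopropylsilyloxy)phenyl]-7-(3-methylbut-2-enyloxy)-4H-chromen-4-one, via (Z)-dienylketene 19 (not isolated), via 4a-H dienone 20 (not isolated)
Conditions: toluene (degassed, dilute), 110 °C
Reagents that add atoms: none
Why: Moore-type benzannulation: the cyclobutenone C1–C4 bond opens in a thermal four-electron conrotatory process to the (Z)-dienylketene 19, the ketene carbon then bonds to pyranone C5 in a thermal six-electron disrotatory electrocyclisation to give dienone 20, and enolisation of its C4a–H, which lies between two carbonyls, delivers the hydrogen-bonded C5 phenol irreversibly. The closest known reactions are the thermal ring expansions of 4-alkenyl- and 4-heteroaryl-4-alkoxycyclobutenones to monoprotected hydroquinones, with the enol-ether C5=C6 bond of the 4-pyranone taking the alkenyl role here. Ring A is the only ring closed, by 6π-electrocyclisation that forms the flavone C5–C4a bond. No stereocentre survives: the transient C4a centre of 20 is racemic and is lost on aromatisation, and the quaternary carbon of 18 becomes aromatic C8. The selectivity required is torquoselectivity in the ring opening, secured by the C4 methoxy donor rotating outward so that the pyranonyl group lies cis to the ketene; the substitution pattern (5-OH, 6-H, 7-O-prenyl, 8-OMe) is already fixed in 18. Methylation before thermolysis closes off lactonisation of the ketene by a free 4-hydroxyl and avoids an air-sensitive hydroquinone, and at 110 °C neither the allyl vinyl ether of 18 and 19 nor the aryl prenyl ether of 21 should undergo Claisen rearrangement at a competitive rate.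

Step 14
Reactants: 21 5-hydroxy-3,8-dimethoxy-2-[3-methoxy-4-(triisopropylsilyloxy)phenyl]-7-(3-methylbut-2-enyloxy)-4H-chromen-4-one
Product: 22 5-hydroxy-2-(4-hydroxy-3-methoxyphenyl)-3,8-dimethoxy-7-(3-methylbut-2-enyloxy)-4H-chromen-4-one (5,4'-dihydroxy-3,8,3'-trimethoxy-7-prenyloxyflavone)
Conditions: TBAF, AcOH, THF, 0 °C
Reagents that add atoms: none
Why: Fluoride-induced cleavage of the aryl silyl ether, buffered with acetic acid so that the phenoxide is protonated at once; the prenyl ether, the methyl ethers and the chelated 5-OH are inert to these conditions.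

**Compound list**

1 | vanillin (4-hydroxy-3-methoxybenzaldehyde) | COc1cc(C=O)ccc1O | starting material
2 | 3-methoxy-4-(triisopropylsilyloxy)benzaldehyde | COc1cc(C=O)ccc1O[Si](C(C)C)(C(C)C)C(C)C | intermediate
3 | furan | c1ccoc1 | starting material
4 | 2-lithiofuran | [Li]c1ccco1 | intermediate
5 | furan-2-yl[3-methoxy-4-(triisopropylsilyloxy)phenyl]methanol (racemic) | COc1cc(C(O)c2ccco2)ccc1O[Si](C(C)C)(C(C)C)C(C)C | intermediate
6 | 6-hydroxy-2-[3-methoxy-4-(triisopropylsilyloxy)phenyl]-2H-pyran-3(6H)-one (mixture of diastereomers) | COc1cc(C2OC(O)C=CC2=O)ccc1O[Si](C(C)C)(C(C)C)C(C)C | intermediate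
7 | 6-methoxy-2-[3-methoxy-4-(triisopropylsilyloxy)phenyl]-2H-pyran-3(6H)-one (mixture of diastereomers) | COc1cc(C2OC(OC)C=CC2=O)ccc1O[Si](C(C)C)(C(C)C)C(C)C | intermediate
8 | 4,5-epoxy-6-methoxy-2-[3-methoxy-4-(triisopropylsilyloxy)phenyl]tetrahydro-2H-pyran-3-one (mixture of diastereomers) | COc1cc(C2OC(OC)C3OC3C2=O)ccc1O[Si](C(C)C)(C(C)C)C(C)C | intermediate
9 | 3-hydroxy-2-[3-methoxy-4-(triisopropylsilyloxy)phenyl]-4H-pyran-4-one | COc1cc(-c2occc(=O)c2O)ccc1O[Si](C(C)C)(C(C)C)C(C)C | intermediate
10 | 3-methoxy-2-[3-methoxy-4-(triisopropylsilyloxy)phenyl]-4H-pyran-4-one | COc1cc(-c2occc(=O)c2OC)ccc1O[Si](C(C)C)(C(C)C)C(C)C | intermediate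
11 | diisopropyl squarate (3,4-diisopropoxycyclobut-3-ene-1,2-dione) | CC(C)OC1=C(OC(C)C)C(=O)C1=O | starting material
12 | 4-hydroxy-2,3-diisopropoxycyclobut-2-en-1-one (racemic) | CC(C)OC1=C(OC(C)C)C(O)C1=O | intermediate
13 | 3-isopropoxycyclobut-3-ene-1,2-dione (isopropyl semisquarate) | CC(C)OC1=CC(=O)C1=O | intermediate
14 | prenol (3-methylbut-2-en-1-ol) | CC(C)=CCO | starting material
15 | 3-(3-methylbut-2-enyloxy)cyclobut-3-ene-1,2-dione (prenyl semisquarate) | CC(C)=CCOC1=CC(=O)C1=O | intermediate
16 | 6-lithio-3-methoxy-2-[3-methoxy-4-(triisopropylsilyloxy)phenyl]-4H-pyran-4-one | COc1cc(-c2oc([Li])cc(=O)c2OC)ccc1O[Si](C(C)C)(C(C)C)C(C)C | intermediate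
17 | 4-hydroxy-4-{5-methoxy-6-[3-methoxy-4-(triisopropylsilyloxy)phenyl]-4-oxo-4H-pyran-2-yl}-3-(3-methylbut-2-enyloxy)cyclobut-2-en-1-one (racemic) | COc1cc(-c2oc(C3(O)C(OCC=C(C)C)=CC3=O)cc(=O)c2OC)ccc1O[Si](C(C)C)(C(C)C)C(C)C | intermediate
18 | 4-methoxy-4-{5-methoxy-6-[3-methoxy-4-(triisopropylsilyloxy)phenyl]-4-oxo-4H-pyran-2-yl}-3-(3-methylbut-2-enyloxy)cyclobut-2-en-1-one (racemic) | COc1cc(-c2oc(C3(OC)C(OCC=C(C)C)=CC3=O)cc(=O)c2OC)ccc1O[Si](C(C)C)(C(C)C)C(C)C | intermediate
19 | (3Z)-4-methoxy-4-{5-methoxy-6-[3-methoxy-4-(triisopropylsilyloxy)phenyl]-4-oxo-4H-pyran-2-yl}-3-(3-methylbut-2-enyloxy)buta-1,3-dien-1-one (dienylketene; pyranonyl cis to the ketene) | COc1cc(-c2oc(/C(OC)=C(\C=C=O)OCC=C(C)C)cc(=O)c2OC)ccc1O[Si](C(C)C)(C(C)C)C(C)C | intermediate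
20 | 3,8-dimethoxy-2-[3-methoxy-4-(triisopropylsilyloxy)phenyl]-7-(3-methylbut-2-enyloxy)-4aH-chromene-4,5-dione (racemic) | COC1=C(c2ccc(O[Si](C(C)C)(C(C)C)C(C)C)c(OC)c2)OC2=C(OC)C(OCC=C(C)C)=CC(=O)C2C1=O | intermediate
21 | 5-hydroxy-3,8-dimethoxy-2-[3-methoxy-4-(triisopropylsilyloxy)phenyl]-7-(3-methylbut-2-enyloxy)-4H-chromen-4-one | COc1cc(-c2oc3c(OC)c(OCC=C(C)C)cc(O)c3c(=O)c2OC)ccc1O[Si](C(C)C)(C(C)C)C(C)C | intermediate
22 | 5-hydroxy-2-(4-hydroxy-3-methoxyphenyl)-3,8-dimethoxy-7-(3-methylbut-2-enyloxy)-4H-chromen-4-one | COc1cc(-c2oc3c(OC)c(OCC=C(C)C)cc(O)c3c(=O)c2OC)ccc1O | target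

**Step count**

Total: 14 steps. Longest linear sequence: 11 steps (steps 1–7, then 11–14); the squarate branch (steps 8–10) joins at step 11.

**Steps most likely to fail**

Step 11. Deprotonation of pyranone 10 may be misdirected toward C5 by lithium coordination to the carbonyl, or the 6-lithio species may add to unmetalated pyranone or decompose before the electrophile arrives. The fallback sets out from 10 and obtains the nucleophile by halogen–metal exchange in an amine-free flask. Zincation with TMPZnCl·LiCl in THF at 25 °C, a base that metalates chromone-type pyranones next to the ring oxygen and gives a stable organozinc, should give the 6-(chlorozincio)pyranone F1. Iodinolysis with I2 should give the 6-iodo-3-methoxy-2-aryl-4H-pyran-4-one F2, which is isolated. Iodine–magnesium exchange with i-PrMgCl·LiCl at −78 °C should then give the pyranonylmagnesium chloride F3, which is added to 15 and quenched with AcOH. The route is rejoined at 17.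

Step 13. The prenyl vinylogous ester may not survive the thermolysis: a [3,3] shift within the four-membered ring or in the ring-opened ketene, or ionisation of the allylic C–O bond, could divert material before the six-electron closure. The fallback sets out from 10 and 13 and carries a robust isopropyl ether through the benzannulation. Lithiopyranone 16 is added to isopropyl semisquarate 13 to give the 4-hydroxy-3-isopropoxy adduct F4, and MeI/Ag2O gives its methyl ether F5. Thermolysis in toluene, or in xylene if needed (the alkyl ether allows it), passes through the isopropoxy dienylketene F6 and the 4a-H dienone F7 to the 7-O-isopropyl flavone F8. BCl3 in CH2Cl2 at −78 to 0 °C cleaves isopropyl aryl ethers much faster than methyl ethers and should give the 7-hydroxyflavone F9. Prenyl bromide with K2CO3 in acetone then alkylates the 7-OH selectively, since the 5-OH is chelated and the 4'-oxygen is silylated. The route is rejoined at 21.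

Step 10. The alkoxy exchange may stall at equilibrium, or the amine may trigger oligomerisation or ring cleavage of the highly electrophilic semisquarate. The fallback sets out from 13: hydrolysis with dilute aqueous HCl in THF gives semisquaric acid (3-hydroxycyclobut-3-ene-1,2-dione) F10. O-alkylation of its silver salt (Ag2O, prenyl bromide, Et2O, dark) gives the ester, both oxygen termini of the delocalised anion leading to the same product. The route is rejoined at 15.

**Further compounds**

F1 | step 11 | 6-(chlorozincio)-3-methoxy-2-[3-methoxy-4-(triisopropylsilyloxy)phenyl]-4H-pyran-4-one | COc1cc(-c2oc([Zn]Cl)cc(=O)c2OC)ccc1O[Si](C(C)C)(C(C)C)C(C)C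
F2 | step 11 | 6-iodo-3-methoxy-2-[3-methoxy-4-(triisopropylsilyloxy)phenyl]-4H-pyran-4-one | COc1cc(-c2oc(I)cc(=O)c2OC)ccc1O[Si](C(C)C)(C(C)C)C(C)C
F3 | step 11 | {5-methoxy-6-[3-methoxy-4-(triisopropylsilyloxy)phenyl]-4-oxo-4H-pyran-2-yl}magnesium chloride | COc1cc(-c2oc([Mg]Cl)cc(=O)c2OC)ccc1O[Si](C(C)C)(C(C)C)C(C)C
F4 | step 13 | 4-hydroxy-3-isopropoxy-4-{5-methoxy-6-[3-methoxy-4-(triisopropylsilyloxy)phenyl]-4-oxo-4H-pyran-2-yl}cyclobut-2-en-1-one (racemic) | COc1cc(-c2oc(C3(O)C(OC(C)C)=CC3=O)cc(=O)c2OC)ccc1O[Si](C(C)C)(C(C)C)C(C)C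
F5 | step 13 | 3-isopropoxy-4-methoxy-4-{5-methoxy-6-[3-methoxy-4-(triisopropylsilyloxy)phenyl]-4-oxo-4H-pyran-2-yl}cyclobut-2-en-1-one (racemic) | COc1cc(-c2oc(C3(OC)C(OC(C)C)=CC3=O)cc(=O)c2OC)ccc1O[Si](C(C)C)(C(C)C)C(C)C
F6 | step 13 | (3Z)-3-isopropoxy-4-methoxy-4-{5-methoxy-6-[3-methoxy-4-(triisopropylsilyloxy)phenyl]-4-oxo-4H-pyran-2-yl}buta-1,3-dien-1-one | COc1cc(-c2oc(/C(OC)=C(\C=C=O)OC(C)C)cc(=O)c2OC)ccc1O[Si](C(C)C)(C(C)C)C(C)C
F7 | step 13 | 7-isopropoxy-3,8-dimethoxy-2-[3-methoxy-4-(triisopropylsilyloxy)phenyl]-4aH-chromene-4,5-dione (racemic) | COC1=C(c2ccc(O[Si](C(C)C)(C(C)C)C(C)C)c(OC)c2)OC2=C(OC)C(OC(C)C)=CC(=O)C2C1=O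
F8 | step 13 | 5-hydroxy-7-isopropoxy-3,8-dimethoxy-2-[3-methoxy-4-(triisopropylsilyloxy)phenyl]-4H-chromen-4-one | COc1cc(-c2oc3c(OC)c(OC(C)C)cc(O)c3c(=O)c2OC)ccc1O[Si](C(C)C)(C(C)C)C(C)C
F9 | step 13 | 5,7-dihydroxy-3,8-dimethoxy-2-[3-methoxy-4-(triisopropylsilyloxy)phenyl]-4H-chromen-4-one | COc1cc(-c2oc3c(OC)c(O)cc(O)c3c(=O)c2OC)ccc1O[Si](C(C)C)(C(C)C)C(C)C
F10 | step 10 | semisquaric acid (3-hydroxycyclobut-3-ene-1,2-dione) | OC1=CC(=O)C1=O
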